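## The problem

Target 23 is a diarylmethane in which two pentasubstituted benzene rings share one CH2 group. Ring A carries the 2-(sulfooxy)ethyl chain on C1, hydrogen on C2, hydroxyls on C3 and C4, bromine on C5 and the bridging methylene on C6. Ring B carries bromine on C2' and C3', hydroxyls on C4' and C5' and one hydrogen on C6'. There is no stereocentre, so the task is regiochemical: each ring keeps a single hydrogen, and the contiguous array CH2Ar/Br/OH/OH on ring A has to be set without ambiguity. The only stereochemical element on the way is the Z geometry of one trisubstituted alkene in the open-chain precursor of ring A, which decides whether that ring can close at all. Three aryl bromides rule out aryllithium chemistry and hydrogenolysis and ask for chemoselectivity in any palladium step and under light. The two catechols are oxidation-prone and should stay etherified until the end. The primary alkyl hydrogen sulfate would not survive Lewis-acid dealkylation, so it must come last and must be placed on the one aliphatic hydroxyl in the presence of four phenols. The enabling feature is the pair of neighbouring oxygen-bearing carbons C3 and C4, flanked by C2–H and C5. This is the pattern that arises when a methoxycarbene carbon (C3) and a carbon monoxide ligand (C4) become adjacent ring atoms, and the hydroxyl so created on C4 sits ortho to C5, where the last bromine belongs.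

## Retrosynthesis

**Sulfate (O–S bond), 23 to 22.** The sulfate ester is cut first because it cannot be carried through the ether cleavages. Pentol 22, 3-bromo-4-[(2,3-dibromo-4,5-dihydroxyphenyl)methyl]-5-(2-hydroxyethyl)benzene-1,2-diol, has the full carbon and halogen pattern. The forward step must sulfate the aliphatic hydroxyl faster than the four less nucleophilic phenols.

**Ethers (three aryl O–CH3 bonds and one O–benzyl bond), 22 to 21.** All four are cut in one Lewis-acid operation. Two methyl groups come with vanillin and the third with the carbene, so no protecting-group step is spent on the phenols. The benzyl ether is chosen for the chain because it survives hot acetic acid, silanolate, the chromate dianion and light, yet falls to the same reagent as the methyl ethers. Precursor 21 is a stable, fully etherified tribromide with one free phenol.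

**C5–Br, 21 to 20.** The third bromine is removed from the position ortho to the only free hydroxyl. Carrying it through ring formation would require a bromo-substituted diene terminus, which is harder to make and to keep. Introducing it afterwards uses the C4 hydroxyl as director against the single competing site C2, which is ortho to a methoxy group only. Phenol 20 is 4-[2-(benzyloxy)ethyl]-5-[(2,3-dibromo-4,5-dimethoxyphenyl)methyl]-2-methoxyphenol.

**Ring A (C3–C4 and C4–C5), 20 to 19.** Cutting these two bonds removes the ring and turns C4 into a carbon monoxide ligand. The precursor is the open-chain pentacarbonylchromium (2Z)-dienyl(methoxy)carbene complex 19. Every ring substituent is then fixed by chain connectivity, which a substitution-based approach to a pentasubstituted ring cannot offer. The forward step needs CO migration to the carbene carbon and six-electron closure of the resulting dienylketene, which is possible only from the Z alkene.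

**Carbene unit (Cr=C and O–CH3), 19 to 15 and 16.** The carbene carbon is traced to an acyl carbon. Acid chloride 15 acylates disodium pentacarbonylchromate 17, made from Cr(CO)6 16, and the acylchromate 18 is O-methylated. The classical route through a dienyllithium is closed by the aryl bromides. Compound 15 comes from methyl ester 13 through the potassium carboxylate 14, a path that never exposes the acid-sensitive (2Z)-dienoic acid to protic acid.

**Diene (C1–C6 bond), 13 to 12 and 8.** The bond between the two alkenes is cut to (Z)-iodoenoate 12 and alkenylboronate 8. This is preferred over a cut at the benzylic bond because the geometry is then bought in one reliable step (anti hydroiodination) and transferred with retention. The forward coupling must take the alkenyl iodide and leave two hindered aryl bromides alone.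

**Iodoenoate, 12 to 9.** Compound 12 goes back through ynoate 11 and benzyl ether 10 to but-3-yn-1-ol 9; three standard steps.

**Boronate and ring B, 8 to 1.** The 1,1-disubstituted alkenylboronate 8 is cut at its C=CH2 bond to geminal diboronate 7 and formaldehyde. Compound 7 is cut at the benzylic C–C bond to benzyl bromide 5 and bis(pinacolboryl)methane 6. This path uses no palladium and no aryl metal and is unambiguous in regiochemistry. Bromide 5 descends through alcohol 4, aldehyde 3 and 5,6-dibromovanillin 2 from vanillin 1, where the aldehyde and the free hydroxyl steer both bromines to the required positions.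

## Roads not taken

**Alternative 1: aryne acyl-alkylation.** The cut removes both ortho carbon arms of ring A. Fluoride would convert silyl triflate A1 into a bromodimethoxy aryne, which inserts into the CH2–carbonyl bond of ring B β-ketoester A2 to give keto ester A3; no ring is formed.
- Merits: the union is highly convergent, the ring A bromine is in place from the start so no late bromination is needed, and neither stoichiometric chromium nor light is involved. In convergence and in avoiding a late regioselective halogenation it is better than the chosen plan.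
- Weak points: A1 is itself a pentasubstituted benzene that needs several steps. The aryl anion formed next to bromine during insertion can expel bromide and open a second aryne channel. The anion must attack a ketone on an ortho-brominated ring, giving a benzophenone with three ortho substituents. That carbonyl then has to be reduced to CH2 and the ester to the alcohol, which adds redox steps in a crowded setting.
- Comparison: the chosen plan delivers the methylene and the chain at their final oxidation levels and fixes regiochemistry by connectivity alone.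

**Alternative 2: biomimetic threefold bromination.** All three C–Br bonds are cut at once. Bromine-free diarylmethane A4, with free hydroxyls on C4 and C4', would take up three equivalents of bromine to give A5.
- Merits: it is the shortest endgame, and every earlier step would be free of aryl bromides. The chemoselectivity burdens of steps 6, 10 and 12 of the chosen route would disappear; in that respect it is clearly better.
- Weak points: five aromatic C–H positions are open and three must be hit. After bromination ortho to the ring B hydroxyl, the second ring B bromine must enter the crowded C2' and not C6'; this preference is established for vanillin, where the aldehyde deactivates the alternative site, but not here. The para-hydroxybenzyl unit invites ipso attack with cleavage of the diarylmethane. A4 itself still has to be assembled.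
- Comparison: the chosen plan fixes the two ring B bromines at the vanillin stage and leaves a single bromination directed by the only free phenol.

**Alternative 3: methoxyfuran cycloaddition.** The cut is at C1–C6 and C4–C5. Furan A6 would add across ethynyl ketone A7, and acid would open the oxygen bridge to give phenol A8.
- Merits: it is metal-free, joins the two fragments and closes ring A in one operation, and the methoxy group controls both the orientation of addition and the direction of bridge opening. The free hydroxyl ends on C4 exactly as in the chosen plan. It is the more convergent ring-forming step.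
- Weak points: A6 is an electron-rich, acid-sensitive furan that is not trivial to prepare. Furan cycloadditions to ynones are reversible and often need forcing conditions. A8 is a diaryl ketone with three ortho substituents that must still be reduced to the methylene.
- Comparison: the chosen plan is longer before the ring closure, but it needs no deoxygenation and its fragment syntheses rest on standard reactions.

Key step: step 13

Assumption: the target is taken as the free hydrogen sulfate as drawn; the final ion exchange sets the acid form.

## Steps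

Step 1
Reactants: 1 vanillin
Product: 2 2,3-dibromo-4-hydroxy-5-methoxybenzaldehyde
Conditions: Br2 (2.2 equiv), Fe powder (cat.), NaOAc, AcOH, 20 °C
Reagents that add atoms: bromine, BrBr
Why: Electrophilic aromatic bromination; the first bromine enters ortho to the free hydroxyl and the second para to the methoxy group, the site between aldehyde and methoxy being deactivated and hindered. This double bromination of vanillin is established.

Step 2
Reactants: 2 2,3-dibromo-4-hydroxy-5-methoxybenzaldehyde
Product: 3 2,3-dibromo-4,5-dimethoxybenzaldehyde
Conditions: MeI, K2CO3, DMF, 20 to 40 °C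
Reagents that add atoms: iodomethane, CI
Why: Williamson O-methylation of an acidic, ortho-brominated phenol; no other nucleophilic site is present.

Step 3
Reactants: 3 2,3-dibromo-4,5-dimethoxybenzaldehyde
Product: 4 (2,3-dibromo-4,5-dimethoxyphenyl)methanol
Conditions: NaBH4, MeOH/THF, 0 °C
Reagents that add atoms: none
Why: Borohydride reduction of an aryl aldehyde; aryl bromides and ethers are inert.

Step 4
Reactants: 4 (2,3-dibromo-4,5-dimethoxyphenyl)methanol
Product: 5 2,3-dibromo-1-(bromomethyl)-4,5-dimethoxybenzene
Conditions: PBr3, CH2Cl2, 0 to 20 °C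
Reagents that add atoms: phosphorus tribromide, BrP(Br)Br
Why: Standard conversion of a benzylic alcohol into the bromide through the phosphite ester.

Step 5
Reactants: 5 2,3-dibromo-1-(bromomethyl)-4,5-dimethoxybenzene; 6 bis(pinacolboryl)methane
Product: 7 2,2'-[2-(2,3-dibromo-4,5-dimethoxyphenyl)ethane-1,1-diyl]bis(4,4,5,5-tetramethyl-1,3,2-dioxaborolane)
Conditions: lithium 2,2,6,6-tetramethylpiperidide (LiTMP), THF, 0 to 20 °C
Reagents that add atoms: none
Why: Deprotonative alkylation of a geminal diboronate; the boron-stabilised carbanion is a soft nucleophile that displaces the benzylic bromide and does not exchange with aryl bromides.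

Step 6
Reactants: 7 geminal diboronate
Product: 8 2-[3-(2,3-dibromo-4,5-dimethoxyphenyl)prop-1-en-2-yl]-4,4,5,5-tetramethyl-1,3,2-dioxaborolane
Conditions: LiTMP, THF, 0 °C; CH2O (gas, from cracked paraformaldehyde), −78 to 20 °C
Reagents that add atoms: formaldehyde, C=O
Why: Boron-Wittig olefination; the α,α-diboryl carbanion adds to formaldehyde and the β-alkoxide eliminates one boryl group as borate, leaving the 1,1-disubstituted alkenylboronate. No regiochemical question arises and no palladium is needed.

Step 7
Reactants: 9 but-3-yn-1-ol
Product: 10 [(but-3-yn-1-yloxy)methyl]benzene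
Conditions: NaH, BnBr, Bu4NI (cat.), THF, 0 to 20 °C
Reagents that add atoms: benzyl bromide, BrCc1ccccc1
Why: Williamson etherification of a primary alkoxide; the alkynyl C–H is not deprotonated by the alkoxide.

Step 8
Reactants: 10 [(but-3-yn-1-yloxy)methyl]benzene
Product: 11 methyl 5-(benzyloxy)pent-2-ynoate
Conditions: n-butyllithium (n-BuLi), THF, −78 °C; ClCO2Me, −78 to 0 °C
Reagents that add atoms: methyl chloroformate, COC(=O)Cl
Why: Acylation of a lithium acetylide with a chloroformate, the standard route to 2-ynoates.

Step 9
Reactants: 11 methyl 5-(benzyloxy)pent-2-ynoate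
Product: 12 methyl (2Z)-5-(benzyloxy)-3-iodopent-2-enoate
Conditions: NaI, AcOH, 115 °C
Reagents that add atoms: sodium iodide, [Na+].[I-]
Why: Conjugate hydroiodination of a 2-ynoate; iodide adds at C3 and protonation occurs anti, so iodine and the ester are cis (Z). The benzyl ether tolerates the weakly acidic medium.

Step 10
Reactants: 12 methyl (2Z)-5-(benzyloxy)-3-iodopent-2-enoate; 8 alkenylboronate
Product: 13 methyl (2Z)-3-[2-(benzyloxy)ethyl]-4-[(2,3-dibromo-4,5-dimethoxyphenyl)methyl]penta-2,4-dienoate
Conditions: Pd(PPh3)4 (5 mol %), K3PO4 (aq.), THF, 45 °C, degassed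
Reagents that add atoms: none
Why: Suzuki–Miyaura coupling; zerovalent palladium inserts into the activated alkenyl C–I bond far faster than into the two hindered, electron-rich aryl C–Br bonds. Transmetalation and reductive elimination retain geometry, so the new vinyl unit stays cis to the ester.

Step 11
Reactants: 13 methyl (2Z)-dienoate
Product: 15 (2Z)-3-[2-(benzyloxy)ethyl]-4-[(2,3-dibromo-4,5-dimethoxyphenyl)methyl]penta-2,4-dienoyl chloride, via potassium carboxylate 14 (not isolated)
Conditions: KOSiMe3, THF, 20 °C; evaporate; (COCl)2, CH2Cl2, 0 °C; used crude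
Reagents that add atoms: oxalyl chloride, ClC(=O)C(=O)Cl; potassium trimethylsilanolate, C[Si](C)(C)[O-].[K+] (potassium of 14)
Why: Anhydrous ester cleavage by silanolate gives the potassium carboxylate, which oxalyl chloride converts into the acid chloride with release of only KCl, CO and CO2. No protic acid is formed that could lactonise the (2Z)-dienoic acid onto its 1,1-disubstituted alkene.

Step 12
Reactants: 15 (2Z)-dienoyl chloride; 16 chromium hexacarbonyl, Cr(CO)6
Product: 19 pentacarbonyl[(2Z)-3-[2-(benzyloxy)ethyl]-4-[(2,3-dibromo-4,5-dimethoxyphenyl)methyl]-1-methoxypenta-2,4-dien-1-ylidene]chromium, via disodium pentacarbonylchromate 17 (not isolated), via sodium acylpentacarbonylchromate 18 (not isolated)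
Conditions: Cr(CO)6, NaC10H8 (sodium naphthalenide, 2.0 equiv), THF, −78 °C; 15, −78 to 0 °C; solvent exchange; Me3OBF4, CH2Cl2, 0 °C, dark
Reagents that add atoms: trimethyloxonium tetrafluoroborate, C[O+](C)C.F[B-](F)(F)F; sodium naphthalenide, [Na+].[CH-]1C=Cc2ccccc2[CH]1 (sodium of 17 and 18)
Why: Acylate route to Fischer alkoxycarbene complexes; the strongly nucleophilic pentacarbonylchromate dianion is acylated at low temperature and the acylchromate oxygen is methylated by the oxonium salt. No dienyllithium is required, and the reductant is used without excess so that the aryl bromides are not reduced.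

Step 13
Reactants: 19 chromium (2Z)-dienyl(methoxy)carbene complex
Product: 20 4-[2-(benzyloxy)ethyl]-5-[(2,3-dibromo-4,5-dimethoxyphenyl)methyl]-2-methoxyphenol
Conditions: hν (450 nm LED or Hg lamp through a ≥ 400 nm filter), CO (1 atm), THF, 20 °C
Reagents that add atoms: none
Why: Irradiation into the metal-to-ligand charge-transfer band makes one cis carbonyl ligand migrate to the carbene carbon, forming C3–C4 and giving a chromium-bound methoxy(dienyl)ketene in which C3 carries the methoxy group. Because the C2=C1 alkene is Z, the ketene carbon C4 and the terminal methylene C5 lie at the ends of a hexatriene and close by a thermally allowed disrotatory six-electron electrocyclisation, forming C4–C5 and ring A as a cyclohexa-2,4-dienone. Enolisation then gives the ortho-methoxyphenol, and under CO the metal is returned as Cr(CO)6. The closest known reaction type is the photochemical ortho-alkoxyphenol benzannulation of chromium dienyl(alkoxy)carbene complexes, a relative of the Dötz reaction in which the diene is preassembled. No stereocentre is formed, and regiochemistry is not at issue because each ring atom is fixed by the chain connectivity. The step needs the Z alkene set in step 9 and kept through steps 10 to 12. It also needs CO insertion to outrun direct five-membered ring closure of the carbene, which the CO atmosphere and light favour, and it needs the aryl bromides to stay intact, which visible light absorbed only by the complex secures.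

Step 14
Reactants: 20 ortho-methoxyphenol
Product: 21 4-[2-(benzyloxy)ethyl]-2-bromo-3-[(2,3-dibromo-4,5-dimethoxyphenyl)methyl]-6-methoxyphenol
Conditions: NBS (1.0 equiv), i-Pr2NH (10 mol %), CH2Cl2, 0 °C, dark
Reagents that add atoms: N-bromosuccinimide, O=C1CCC(=O)N1Br
Why: Amine-mediated ortho-bromination of a phenol; the para position is blocked, C5 is the only site ortho to the hydroxyl, and the competing C2 is activated by a methoxy group only. Ring B is deactivated by two bromines.

Step 15
Reactants: 21 tribromide
Product: 22 3-bromo-4-[(2,3-dibromo-4,5-dihydroxyphenyl)methyl]-5-(2-hydroxyethyl)benzene-1,2-diol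
Conditions: BBr3 (8 equiv), CH2Cl2, −78 to 20 °C; H2O, 0 °C
Reagents that add atoms: none
Why: Lewis-acid dealkylation; bromide displaces methyl from the three complexed aryl methyl ethers and benzyl from the alkyl benzyl ether, and hydrolysis of the borates frees the four phenols and the primary alcohol. Aryl C–Br bonds are inert.

Step 16
Reactants: 22 pentol
Product: 23 2-{3-bromo-2-[(2,3-dibromo-4,5-dihydroxyphenyl)methyl]-4,5-dihydroxyphenyl}ethyl hydrogen sulfate
Conditions: SO3·pyridine (1.2 equiv), DMF, 0 °C; cation-exchange resin (H+ form)
Reagents that add atoms: sulfur trioxide–pyridine, O=S(=O)([O-])[n+]1ccccc1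
Why: O-Sulfation with an amine–sulfur trioxide complex; without added base the aliphatic primary hydroxyl is the most nucleophilic oxygen, while the hindered, bromine-deactivated phenols react more slowly, so a near-stoichiometric charge at low temperature should favour the alkyl sulfate.

## Compound list

1 | vanillin | COc1cc(C=O)ccc1O | starting material
2 | 2,3-dibromo-4-hydroxy-5-methoxybenzaldehyde | O=Cc1cc(OC)c(O)c(Br)c1Br | intermediate
3 | 2,3-dibromo-4,5-dimethoxybenzaldehyde | O=Cc1cc(OC)c(OC)c(Br)c1Br | intermediate
4 | (2,3-dibromo-4,5-dimethoxyphenyl)methanol | OCc1cc(OC)c(OC)c(Br)c1Br | intermediate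
5 | 2,3-dibromo-1-(bromomethyl)-4,5-dimethoxybenzene | BrCc1cc(OC)c(OC)c(Br)c1Br | intermediate
6 | bis(pinacolboryl)methane, 2,2'-methylenebis(4,4,5,5-tetramethyl-1,3,2-dioxaborolane) | CC1(C)OB(CB2OC(C)(C)C(C)(C)O2)OC1(C)C | starting material
7 | 2,2'-[2-(2,3-dibromo-4,5-dimethoxyphenyl)ethane-1,1-diyl]bis(4,4,5,5-tetramethyl-1,3,2-dioxaborolane) | COc1cc(CC(B2OC(C)(C)C(C)(C)O2)B2OC(C)(C)C(C)(C)O2)c(Br)c(Br)c1OC | intermediate
8 | 2-[3-(2,3-dibromo-4,5-dimethoxyphenyl)prop-1-en-2-yl]-4,4,5,5-tetramethyl-1,3,2-dioxaborolane | C=C(Cc1cc(OC)c(OC)c(Br)c1Br)B1OC(C)(C)C(C)(C)O1 | intermediate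
9 | but-3-yn-1-ol | C#CCCO | starting material
10 | [(but-3-yn-1-yloxy)methyl]benzene | C#CCCOCc1ccccc1 | intermediate
11 | methyl 5-(benzyloxy)pent-2-ynoate | COC(=O)C#CCCOCc1ccccc1 | intermediate
12 | methyl (2Z)-5-(benzyloxy)-3-iodopent-2-enoate | COC(=O)/C=C(\I)CCOCc1ccccc1 | intermediate
13 | methyl (2Z)-3-[2-(benzyloxy)ethyl]-4-[(2,3-dibromo-4,5-dimethoxyphenyl)methyl]penta-2,4-dienoate | COC(=O)/C=C(\C(=C)Cc1cc(OC)c(OC)c(Br)c1Br)CCOCc1ccccc1 | intermediate
14 | potassium (2Z)-3-[2-(benzyloxy)ethyl]-4-[(2,3-dibromo-4,5-dimethoxyphenyl)methyl]penta-2,4-dienoate | [K+].[O-]C(=O)/C=C(\C(=C)Cc1cc(OC)c(OC)c(Br)c1Br)CCOCc1ccccc1 | intermediate (not isolated)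
15 | (2Z)-3-[2-(benzyloxy)ethyl]-4-[(2,3-dibromo-4,5-dimethoxyphenyl)methyl]penta-2,4-dienoyl chloride | O=C(Cl)/C=C(\C(=C)Cc1cc(OC)c(OC)c(Br)c1Br)CCOCc1ccccc1 | intermediate
16 | chromium hexacarbonyl, Cr(CO)6 | O=C=[Cr](=C=O)(=C=O)(=C=O)(=C=O)=C=O | starting material
17 | disodium pentacarbonylchromate, Na2Cr(CO)5 | [Na+].[Na+].O=C=[Cr-2](=C=O)(=C=O)(=C=O)=C=O | intermediate (not isolated)
18 | sodium pentacarbonyl[(2Z)-3-[2-(benzyloxy)ethyl]-4-[(2,3-dibromo-4,5-dimethoxyphenyl)methyl]penta-2,4-dienoyl]chromate | [Na+].O=C(/C=C(\C(=C)Cc1cc(OC)c(OC)c(Br)c1Br)CCOCc1ccccc1)[Cr-](=C=O)(=C=O)(=C=O)(=C=O)=C=O | intermediate (not isolated)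
19 | pentacarbonyl[(2Z)-3-[2-(benzyloxy)ethyl]-4-[(2,3-dibromo-4,5-dimethoxyphenyl)methyl]-1-methoxypenta-2,4-dien-1-ylidene]chromium | COC(=[Cr](=C=O)(=C=O)(=C=O)(=C=O)=C=O)/C=C(\C(=C)Cc1cc(OC)c(OC)c(Br)c1Br)CCOCc1ccccc1 | intermediate
20 | 4-[2-(benzyloxy)ethyl]-5-[(2,3-dibromo-4,5-dimethoxyphenyl)methyl]-2-methoxyphenol | COc1cc(CCOCc2ccccc2)c(Cc2cc(OC)c(OC)c(Br)c2Br)cc1O | intermediate
21 | 4-[2-(benzyloxy)ethyl]-2-bromo-3-[(2,3-dibromo-4,5-dimethoxyphenyl)methyl]-6-methoxyphenol | COc1cc(CCOCc2ccccc2)c(Cc2cc(OC)c(OC)c(Br)c2Br)c(Br)c1O | intermediate
22 | 3-bromo-4-[(2,3-dibromo-4,5-dihydroxyphenyl)methyl]-5-(2-hydroxyethyl)benzene-1,2-diol | OCCc1cc(O)c(O)c(Br)c1Cc1cc(O)c(O)c(Br)c1Br | intermediate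
23 | 2-{3-bromo-2-[(2,3-dibromo-4,5-dihydroxyphenyl)methyl]-4,5-dihydroxyphenyl}ethyl hydrogen sulfate | O=S(=O)(O)OCCc1cc(O)c(O)c(Br)c1Cc1cc(O)c(O)c(Br)c1Br | target

## Step count and least certain steps

Total: 16 steps. Longest linear sequence: 13 steps (steps 1 to 6, then 10 to 16); the branch from but-3-yn-1-ol adds steps 7 to 9.

**Step 13 (key step).** The most likely failure is that the open-chain dienylcarbene does not follow the ketene path. The reactive s-cis conformer is sparsely populated without a ring to hold it. Direct five-membered ring closure without CO insertion, light-driven Z to E isomerisation, or oxidative loss of the metal may then win.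
Fallback, from 19 back to 20: the thermal isonitrile variant of the same ring closure. Heating 19 with tert-butyl isocyanide in THF should give, through a ketenimine and the same six-electron closure, N-tert-butyl-4-[2-(benzyloxy)ethyl]-5-[(2,3-dibromo-4,5-dimethoxyphenyl)methyl]-2-methoxyaniline F1. Acid-mediated loss of the tert-butyl group (CF3CO2H, 60 °C) would give 4-[2-(benzyloxy)ethyl]-5-[(2,3-dibromo-4,5-dimethoxyphenyl)methyl]-2-methoxyaniline F2. Diazotisation (NaNO2, H2SO4, 0 °C) and Sandmeyer-type hydroxylation (Cu2O, Cu(NO3)2, H2O) would return phenol 20.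

**Step 12.** Electron transfer from the chromate dianion to the conjugated dienoyl chloride or to the aryl bromides may compete with acylation. The (2Z)-dienoyl chloride may also cyclise or isomerise before it is captured.
Fallback, from 4 back to 22: leave the organochromium route and use a Friedel–Crafts union. Homovanillyl alcohol diacetate, 4-(2-acetoxyethyl)-2-methoxyphenyl acetate F3 (from commercial homovanillyl alcohol and Ac2O), is benzylated with alcohol 4 (BF3·OEt2 or AlCl3, CH2Cl2, 0 °C) para to its methoxy group, giving 4-(2-acetoxyethyl)-5-[(2,3-dibromo-4,5-dimethoxyphenyl)methyl]-2-methoxyphenyl acetate F4. Methanolysis (K2CO3, MeOH) gives 5-[(2,3-dibromo-4,5-dimethoxyphenyl)methyl]-4-(2-hydroxyethyl)-2-methoxyphenol F5. Bromination as in step 14 gives 2-bromo-3-[(2,3-dibromo-4,5-dimethoxyphenyl)methyl]-4-(2-hydroxyethyl)-6-methoxyphenol F6, and BBr3 returns 22.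

**Step 6.** Formaldehyde may polymerise faster than the hindered carbanion captures it, or the carbanion may be quenched by protonation, leaving the saturated diboronate.
Fallback, from 5 back to 8: CuBr-catalysed coupling of 5 with ethynylmagnesium bromide gives 2,3-dibromo-4,5-dimethoxy-1-(prop-2-yn-1-yl)benzene F7. Markovnikov bromoboration with B-bromo-9-borabicyclo[3.3.1]nonane followed by protonolysis with AcOH gives 2,3-dibromo-1-(2-bromoprop-2-en-1-yl)-4,5-dimethoxybenzene F8. Miyaura borylation of the alkenyl bromide (B2pin2, PdCl2(PPh3)2, PPh3, KOPh, toluene, 50 °C) returns 8.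

**Step 10.** Competing oxidative addition into an aryl C–Br bond, protodeboronation of the hindered alkenylboronate, or partial loss of the Z geometry at the β-palladated enoate would erode the coupling.
Fallback, from 12 and 5 back to 13: form the alkene–alkene bond before any aryl bromide is present, then make the benzylic bond. Mono-coupling of 12 with 1,1-bis(pinacolboryl)ethene (Pd(PPh3)4, K3PO4) gives methyl (2Z)-5-(benzyloxy)-3-[1-(4,4,5,5-tetramethyl-1,3,2-dioxaborolan-2-yl)ethenyl]pent-2-enoate F9. A benzyl–alkenyl Suzuki–Miyaura coupling of F9 with bromide 5, in which the benzylic C–Br bond is the reactive site, returns 13.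

**Step 16.** Sulfation may spread to the phenols or go twice, since the selectivity is kinetic only, and the free catechols may oxidise during work-up.
Fallback, from 22 back to 23: differentiate by protection. Phenol-selective acetylation under Schotten–Baumann conditions (Ac2O, aqueous NaHCO3, 0 °C, argon) gives 3-bromo-4-[(2,3-dibromo-4,5-diacetoxyphenyl)methyl]-5-(2-hydroxyethyl)-1,2-phenylene diacetate F10. Sulfation with SO3·pyridine gives 2-{3-bromo-2-[(2,3-dibromo-4,5-diacetoxyphenyl)methyl]-4,5-diacetoxyphenyl}ethyl hydrogen sulfate F11. Ammonolysis of the four aryl acetates (NH3, MeOH, 0 °C) returns 23.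

## Further compounds

F1 | step 13 | N-tert-butyl-4-[2-(benzyloxy)ethyl]-5-[(2,3-dibromo-4,5-dimethoxyphenyl)methyl]-2-methoxyaniline | COc1cc(CCOCc2ccccc2)c(Cc2cc(OC)c(OC)c(Br)c2Br)cc1NC(C)(C)C
F2 | step 13 | 4-[2-(benzyloxy)ethyl]-5-[(2,3-dibromo-4,5-dimethoxyphenyl)methyl]-2-methoxyaniline | COc1cc(CCOCc2ccccc2)c(Cc2cc(OC)c(OC)c(Br)c2Br)cc1N
F3 | step 12 | 4-(2-acetoxyethyl)-2-methoxyphenyl acetate | CC(=O)OCCc1ccc(OC(C)=O)c(OC)c1
F4 | step 12 | 4-(2-acetoxyethyl)-5-[(2,3-dibromo-4,5-dimethoxyphenyl)methyl]-2-methoxyphenyl acetate | CC(=O)OCCc1cc(OC)c(OC(C)=O)cc1Cc1cc(OC)c(OC)c(Br)c1Br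
F5 | step 12 | 5-[(2,3-dibromo-4,5-dimethoxyphenyl)methyl]-4-(2-hydroxyethyl)-2-methoxyphenol | OCCc1cc(OC)c(O)cc1Cc1cc(OC)c(OC)c(Br)c1Br
F6 | step 12 | 2-bromo-3-[(2,3-dibromo-4,5-dimethoxyphenyl)methyl]-4-(2-hydroxyethyl)-6-methoxyphenol | OCCc1cc(OC)c(O)c(Br)c1Cc1cc(OC)c(OC)c(Br)c1Br
F7 | step 6 | 2,3-dibromo-4,5-dimethoxy-1-(prop-2-yn-1-yl)benzene | C#CCc1cc(OC)c(OC)c(Br)c1Br
F8 | step 6 | 2,3-dibromo-1-(2-bromoprop-2-en-1-yl)-4,5-dimethoxybenzene | C=C(Br)Cc1cc(OC)c(OC)c(Br)c1Br
F9 | step 10 | methyl (2Z)-5-(benzyloxy)-3-[1-(4,4,5,5-tetramethyl-1,3,2-dioxaborolan-2-yl)ethenyl]pent-2-enoate | COC(=O)/C=C(\C(=C)B1OC(C)(C)C(C)(C)O1)CCOCc1ccccc1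
F10 | step 16 | 3-bromo-4-[(2,3-dibromo-4,5-diacetoxyphenyl)methyl]-5-(2-hydroxyethyl)-1,2-phenylene diacetate | CC(=O)Oc1cc(CCO)c(Cc2cc(OC(C)=O)c(OC(C)=O)c(Br)c2Br)c(Br)c1OC(C)=O
F11 | step 16 | 2-{3-bromo-2-[(2,3-dibromo-4,5-diacetoxyphenyl)methyl]-4,5-diacetoxyphenyl}ethyl hydrogen sulfate | CC(=O)Oc1cc(CCOS(=O)(=O)O)c(Cc2cc(OC(C)=O)c(OC(C)=O)c(Br)c2Br)c(Br)c1OC(C)=O
A1 | alternative 1 | 2-bromo-3,4-dimethoxy-6-(trimethylsilyl)phenyl trifluoromethanesulfonate | C[Si](C)(C)c1cc(OC)c(OC)c(Br)c1OS(=O)(=O)C(F)(F)F
A2 | alternative 1 | methyl 3-(2,3-dibromo-4,5-dimethoxyphenyl)-3-oxopropanoate | COC(=O)CC(=O)c1cc(OC)c(OC)c(Br)c1Br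
A3 | alternative 1 | methyl 2-[3-bromo-2-(2,3-dibromo-4,5-dimethoxybenzoyl)-4,5-dimethoxyphenyl]acetate | COC(=O)Cc1cc(OC)c(OC)c(Br)c1C(=O)c1cc(OC)c(OC)c(Br)c1Br
A4 | alternative 2 | 5-[(4-hydroxy-3-methoxyphenyl)methyl]-4-(2-hydroxyethyl)-2-methoxyphenol | COc1cc(CCO)c(Cc2ccc(O)c(OC)c2)cc1O
A5 | alternative 2 | 2-bromo-3-[(2,3-dibromo-4-hydroxy-5-methoxyphenyl)methyl]-4-(2-hydroxyethyl)-6-methoxyphenol | COc1cc(CCO)c(Cc2cc(OC)c(O)c(Br)c2Br)c(Br)c1O
A6 | alternative 3 | 2-[2-(benzyloxy)ethyl]-4-methoxyfuran | COc1coc(CCOCc2ccccc2)c1
A7 | alternative 3 | 1-(2,3-dibromo-4,5-dimethoxyphenyl)prop-2-yn-1-one | C#CC(=O)c1cc(OC)c(OC)c(Br)c1Br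
A8 | alternative 3 | {2-[2-(benzyloxy)ethyl]-5-hydroxy-4-methoxyphenyl}(2,3-dibromo-4,5-dimethoxyphenyl)methanone | COc1cc(CCOCc2ccccc2)c(C(=O)c2cc(OC)c(OC)c(Br)c2Br)cc1O
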